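**Retrosynthetic overview**
1. Target 19 ⇐ benzoylation of the primary C7–OH of triol 18 ⇐ C5 benzoate 17 ⇐ C3 acetate 15 ⇐ triol 13; a C6/C7 silylene separates O3 from O6 and fixes the ring so that O5 can be told from O4.
2. 13 ⇐ allylic alcohol 12 ⇐ ester 11 ⇐ enol triflate 10 (C7 from CO) ⇐ cyclohexanone 7.
3. 7 ⇐ intramolecular aldol (C2–C3 bond) of the 6-deoxy-hexos-5-ulose 6, released from lactol 5 ⇐ L-rhamnose 1 (acetonide, anomeric benzyl, C5 oxidation, hydrogenolysis).
4. Feature used: the six-membered carbocycle has a single unoxygenated ring carbon, the vinylic C2–H. It is the C6 methyl of L-rhamnose, and C4, C5, C6 (O4/O5 cis, O5/O6 trans) are rhamnose C2, C3, C4, so only C3 is new.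
5. Ring order: the carbocycle (step 5) is the only ring of the target; the dioxolane (step 1) and the silylene (step 11) are temporary.

Key step: step 5

Numbering used for all carbocycles: C1 (ketone carbon, later the alkene carbon bearing C7), C2 (from the rhamnose methyl), C3 (from rhamnose C1), C4, C5, C6 (from rhamnose C2, C3, C4). Drawn with C1→C6 clockwise, O3 and O6 point toward the viewer and O4 and O5 away; the target is (3R,4S,5R,6S) in this numbering.

Assumption: 2, 3, 4 and 5 are handled as anomeric mixtures (α-anomer drawn), which is harmless because the anomeric carbon becomes the aldehyde carbon of 6; L-rhamnose is used as its commercial monohydrate.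

**Step 1**
Reactants: 1 L-rhamnose
Product: 2 2,3-O-isopropylidene-α-L-rhamnofuranose
Conditions: Me2C(OMe)2, TsOH·H2O (cat.), acetone, rt; Et3N
Reagents that add atoms: 2,2-dimethoxypropane, COC(C)(C)OC
Why: Acid-catalysed ketalization under thermodynamic control captures the cis-2,3-diol in the furanose form as a cis-fused dioxolane and leaves only the anomeric and the C5 hydroxyl free, without touching a stereocentre.

**Step 2**
Reactants: 2 2,3-O-isopropylidene-α-L-rhamnofuranose
Product: 3 benzyl 2,3-O-isopropylidene-α-L-rhamnofuranoside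
Conditions: NaH (1.0 equiv), BnBr (1.05 equiv), THF–DMF, 0 °C
Reagents that add atoms: benzyl bromide, BrCc1ccccc1
Why: Anomeric O-alkylation of the Williamson type: one equivalent of base deprotonates the hemiacetal hydroxyl, which is several pKa units more acidic than the secondary C5 hydroxyl, and the anomeric alkoxide is benzylated.

**Step 3**
Reactants: 3 benzyl 2,3-O-isopropylidene-α-L-rhamnofuranoside
Product: 4 benzyl 6-deoxy-2,3-O-isopropylidene-α-L-lyxo-hexofuranosid-5-ulose
Conditions: Dess–Martin periodinane, CH2Cl2, 0 °C → rt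
Reagents that add atoms: none
Why: Dess–Martin oxidation of the only free secondary alcohol gives the methyl ketone under non-basic conditions, so the neighbouring furanoside carbon C4 (α to the new ketone) keeps its configuration.

**Step 4**
Reactants: 4 benzyl 6-deoxy-2,3-O-isopropylidene-α-L-lyxo-hexofuranosid-5-ulose
Product: 5 6-deoxy-2,3-O-isopropylidene-L-lyxo-hexofuranos-5-ulose
Conditions: H2 (1 atm), 10% Pd/C, EtOAc, rt
Reagents that add atoms: none
Why: Hydrogenolysis of the benzylic C–O bond frees the hemiacetal under neutral conditions that leave the ketone and the acetonide untouched.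

**Step 5**
Reactants: 5 6-deoxy-2,3-O-isopropylidene-L-lyxo-hexofuranos-5-ulose
Product: 7 (3R,4S,5R,6R)-3,6-dihydroxy-4,5-(isopropylidenedioxy)cyclohexan-1-one, via open-chain keto aldehyde 6 (not isolated)
Conditions: DBU (0.2 equiv), CH2Cl2, 0 °C → rt; AcOH quench
Reagents that add atoms: none
Why: The amidine base opens lactol 5 to the 1,5-keto aldehyde 6 and enolizes its methyl ketone toward the methyl carbon (C2), which adds to the aldehyde carbon (C3) in an intramolecular aldol addition; the closest known reaction type is the aldol closure of 6-deoxyhexos-5-uloses that ends a Ferrier carbocyclization, run here without divalent mercury. The six-membered carbocycle closes in the 6-(enolendo)-exo-trig mode. Regioselectivity is secured by ring size: only the methyl enolate reaches the aldehyde through an unstrained ring, since bond formation from C6 or from the aldehyde α-carbon C4 would give a cyclobutane, so enolization there is unproductive. The new stereocentre C3 is set in a chair-like transition state with O5 and O6 equatorial and, forced by the cis-fused dioxolane, O4 axial; the aldehyde C=O takes the axial position anti to the C4–O bond (Cornforth-type dipole minimisation, and the position from which the protonated amidine can bridge it to the enolate oxygen), which puts the C3 hydroxyl trans to O4 and trans to O5. C4, C5 and C6 are carried over from rhamnose C2, C3 and C4, and at the enolizable C6 the wanted arrangement (OH equatorial, trans to O5) is also the more stable one in the cyclohexanone. The step needs kinetic control, so a sub-stoichiometric base, low temperature and an acidic quench are used to keep the β-hydroxy ketone from retro-aldol equilibration and from E1cB loss of water.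

**Step 6**
Reactants: 7 (3R,4S,5R,6R)-3,6-dihydroxy-4,5-(isopropylidenedioxy)cyclohexan-1-one
Product: 8 3,6-bis-O-TBS ether of 7
Conditions: TBSOTf (2.4 equiv), 2,6-lutidine, CH2Cl2, −78 → 0 °C
Reagents that add atoms: tert-butyldimethylsilyl triflate, CC(C)(C)[Si](C)(C)OS(=O)(=O)C(F)(F)F
Why: Silyl ether formation with a silyl triflate and a hindered pyridine base is fast at low temperature and mild enough to spare the β-hydroxy ketone from E1cB dehydration, and both hydroxyls are protected alike because they need not be told apart here.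

**Step 7**
Reactants: 8 3,6-bis-O-TBS ether of 7
Product: 10 C1 enol triflate of 8 (C1=C2), via potassium enolate 9 (not isolated)
Conditions: KN(SiMe3)2 (1.1 equiv), THF, −78 °C; then N-(5-chloro-2-pyridyl)triflimide, −78 °C
Reagents that add atoms: N-(5-chloropyridin-2-yl)bis(trifluoromethanesulfonyl)imide, O=S(=O)(N(c1ccc(Cl)cn1)S(=O)(=O)C(F)(F)F)C(F)(F)F
Why: Kinetic enolization with a bulky amide removes a proton from the C2 methylene and not from the C6 methine shielded by its OTBS group, and O-sulfonylation of the enolate at −78 °C (enol triflate formation) should outrun loss of the poor silyloxide leaving group from C3.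

**Step 8**
Reactants: 10 C1 enol triflate of 8
Product: 11 methyl ester (CO2Me on C1, C1=C2, 3,6-bis-OTBS, 4,5-acetonide)
Conditions: Pd(PPh3)4 (5 mol %), CO (1 atm), MeOH, Et3N, DMF, 60 °C
Reagents that add atoms: carbon monoxide, [C-]#[O+]; methanol, CO
Why: Palladium-catalysed alkoxycarbonylation of a vinyl triflate (oxidative addition of zerovalent palladium into the C–OTf bond, CO insertion, methanolysis of the acyl complex) attaches C7 to C1 with the alkene fixed at C1=C2.

**Step 9**
Reactants: 11 methyl ester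
Product: 12 allylic alcohol (C7H2OH on C1, 3,6-bis-OTBS, 4,5-acetonide)
Conditions: i-Bu2AlH (2.5 equiv), CH2Cl2, −78 → 0 °C; aq. potassium sodium tartrate
Reagents that add atoms: none
Why: Hydride reduction of the conjugated ester with DIBAL-H proceeds by 1,2-addition to the allylic alcohol and leaves silyl ethers and acetonide intact.

**Step 10**
Reactants: 12 allylic alcohol
Product: 13 triol (C3–OH, C6–OH, C7–OH; 4,5-acetonide)
Conditions: Bu4NF (3 equiv), THF, 0 °C → rt
Reagents that add atoms: none
Why: Fluoride-induced desilylation removes both TBS ethers, and since no ester is present at this stage the basic fluoride cannot cause acyl migration.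

**Step 11**
Reactants: 13 triol
Product: 14 6,7-O-(di-tert-butylsilylene) derivative of 13 (C3–OH free)
Conditions: t-Bu2Si(OTf)2 (1.05 equiv), 2,6-lutidine, CH2Cl2, −40 → 0 °C
Reagents that add atoms: di-tert-butylsilyl bis(trifluoromethanesulfonate), CC(C)(C)[Si](OS(=O)(=O)C(F)(F)F)(OS(=O)(=O)C(F)(F)F)C(C)(C)C
Why: Cyclic silylene formation is possible only for the 1,3-related C6 and C7 hydroxyls (six-membered ring), whereas the C3 hydroxyl has no free partner, so O3 and O6 are differentiated by constitution and not by a rate difference.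

**Step 12**
Reactants: 14 silylene alcohol
Product: 15 3-O-acetate of 14
Conditions: Ac2O, pyridine, DMAP (cat.), CH2Cl2, 0 °C → rt
Reagents that add atoms: acetic anhydride, CC(=O)OC(C)=O
Why: DMAP-catalysed acylation of the only free hydroxyl installs the C3 acetate with retention, as the C–O bond is not touched.

**Step 13**
Reactants: 15 3-O-acetate
Product: 16 4,5-diol (3-O-acetyl, 6,7-O-silylene)
Conditions: CF3CO2H–H2O (9:1), CH2Cl2, 0 °C
Reagents that add atoms: none
Why: Acid hydrolysis of the isopropylidene ketal frees the cis-4,5-diol while the di-tert-butylsilylene of a 1,3-diol and the esters should survive brief aqueous acid, and the acetate cannot migrate because O3 and O4 are held trans-diaxial.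

**Step 14**
Reactants: 16 4,5-diol
Product: 17 5-O-benzoate of 16 (C4–OH free)
Conditions: BzCl (1.1 equiv), Me2SnCl2 (5 mol %), i-Pr2NEt, THF, rt
Reagents that add atoms: benzoyl chloride, O=C(Cl)c1ccccc1
Why: Tin-templated regioselective monoacylation of a cis-1,2-diol goes to the equatorial oxygen, and the silylene ring, which needs O6 pseudo-equatorial, fixes the half-chair with O5 equatorial and O4 axial, so the benzoate is placed on O5.

**Step 15**
Reactants: 17 5-O-benzoate
Product: 18 3-O-acetyl-5-O-benzoyl triol (C4–OH, C6–OH, C7–OH)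
Conditions: HF·pyridine, pyridine, THF, 0 °C → rt
Reagents that add atoms: none
Why: Fluoride cleavage of the Si–O bonds removes the silylene under weakly acidic conditions in which acetate and benzoate should neither hydrolyse nor migrate.

**Step 16**
Reactants: 18 3-O-acetyl-5-O-benzoyl triol
Product: 19 target, (3R,4S,5R,6S)-3-acetoxy-5-benzoyloxy-1-(benzoyloxymethyl)-4,6-dihydroxycyclohex-1-ene
Conditions: BzCl (1.05 equiv), 2,4,6-collidine, CH2Cl2, −40 °C
Reagents that add atoms: benzoyl chloride, O=C(Cl)c1ccccc1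
Why: Selective acylation of the primary allylic hydroxyl in the presence of two secondary hydroxyls relies on its far higher rate at low temperature, and the weak, hindered base limits ester migration to the neighbouring free hydroxyls.

**Compound list**
1 | L-rhamnose (6-deoxy-L-mannose) | O=C[C@H](O)[C@H](O)[C@@H](O)[C@@H](O)C | starting material
2 | 2,3-O-isopropylidene-α-L-rhamnofuranose | O[C@@H]1O[C@@H]([C@@H](O)C)[C@H]2OC(C)(C)O[C@@H]12 | intermediate
3 | benzyl 2,3-O-isopropylidene-α-L-rhamnofuranoside | c1ccccc1CO[C@@H]1O[C@@H]([C@@H](O)C)[C@H]2OC(C)(C)O[C@@H]12 | intermediate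
4 | benzyl 6-deoxy-2,3-O-isopropylidene-α-L-lyxo-hexofuranosid-5-ulose | c1ccccc1CO[C@@H]1O[C@@H](C(C)=O)[C@H]2OC(C)(C)O[C@@H]12 | intermediate
5 | 6-deoxy-2,3-O-isopropylidene-L-lyxo-hexofuranos-5-ulose (keto lactol) | O[C@@H]1O[C@@H](C(C)=O)[C@H]2OC(C)(C)O[C@@H]12 | intermediate
6 | 6-deoxy-2,3-O-isopropylidene-aldehydo-L-lyxo-hexos-5-ulose (open-chain form of 5) | CC(=O)[C@H](O)[C@H]1OC(C)(C)O[C@H]1C=O | intermediate (not isolated)
7 | (3R,4S,5R,6R)-3,6-dihydroxy-4,5-(isopropylidenedioxy)cyclohexan-1-one | O[C@@H]1CC(=O)[C@H](O)[C@H]2OC(C)(C)O[C@@H]12 | intermediate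
8 | 3,6-bis-O-TBS ether of 7 | CC(C)(C)[Si](C)(C)O[C@@H]1CC(=O)[C@H](O[Si](C)(C)C(C)(C)C)[C@H]2OC(C)(C)O[C@@H]12 | intermediate
9 | potassium C1–C2 enolate of 8 | CC(C)(C)[Si](C)(C)O[C@@H]1C=C([O-])[C@H](O[Si](C)(C)C(C)(C)C)[C@H]2OC(C)(C)O[C@@H]12.[K+] | intermediate (not isolated)
10 | C1 enol triflate of 8 (C1=C2) | CC(C)(C)[Si](C)(C)O[C@@H]1C=C(OS(=O)(=O)C(F)(F)F)[C@H](O[Si](C)(C)C(C)(C)C)[C@H]2OC(C)(C)O[C@@H]12 | intermediate
11 | methyl ester (CO2Me on C1, C1=C2, 3,6-bis-OTBS, 4,5-acetonide) | CC(C)(C)[Si](C)(C)O[C@@H]1C=C(C(=O)OC)[C@H](O[Si](C)(C)C(C)(C)C)[C@H]2OC(C)(C)O[C@@H]12 | intermediate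
12 | allylic alcohol (C7H2OH, 3,6-bis-OTBS, 4,5-acetonide) | CC(C)(C)[Si](C)(C)O[C@@H]1C=C(CO)[C@H](O[Si](C)(C)C(C)(C)C)[C@H]2OC(C)(C)O[C@@H]12 | intermediate
13 | triol (C3–OH, C6–OH, C7–OH; 4,5-acetonide) | O[C@@H]1C=C(CO)[C@H](O)[C@H]2OC(C)(C)O[C@@H]12 | intermediate
14 | 6,7-O-(di-tert-butylsilylene) derivative of 13 | O[C@@H]1C=C2CO[Si](C(C)(C)C)(C(C)(C)C)O[C@@H]2[C@H]3OC(C)(C)O[C@@H]13 | intermediate
15 | 3-O-acetate of 14 | CC(=O)O[C@@H]1C=C2CO[Si](C(C)(C)C)(C(C)(C)C)O[C@@H]2[C@H]3OC(C)(C)O[C@@H]13 | intermediate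
16 | 4,5-diol (3-O-acetyl, 6,7-O-silylene) | CC(=O)O[C@@H]1C=C2CO[Si](C(C)(C)C)(C(C)(C)C)O[C@@H]2[C@@H](O)[C@H]1O | intermediate
17 | 5-O-benzoate of 16 | CC(=O)O[C@@H]1C=C2CO[Si](C(C)(C)C)(C(C)(C)C)O[C@@H]2[C@@H](OC(=O)c3ccccc3)[C@H]1O | intermediate
18 | 3-O-acetyl-5-O-benzoyl triol (C4–OH, C6–OH, C7–OH) | CC(=O)O[C@@H]1C=C(CO)[C@H](O)[C@@H](OC(=O)c2ccccc2)[C@H]1O | intermediate
19 | (3R,4S,5R,6S)-3-acetoxy-5-benzoyloxy-1-(benzoyloxymethyl)-4,6-dihydroxycyclohex-1-ene | CC(=O)O[C@@H]1C=C(COC(=O)c2ccccc2)[C@H](O)[C@@H](OC(=O)c2ccccc2)[C@H]1O | target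

**Step count**
Total: 16 steps. Longest linear sequence: 16 steps from L-rhamnose.

**Steps most likely to fail**

1. Step 5 (key aldol). The lactol may open slowly, which gives time for enolization on the oxygenated side of the ketone. That would epimerize C6 (in the furanose the acetyl group sits on the concave face, so the epimeric lactol is favoured) or shift the carbonyl through the enediol. The aldehyde α-carbon of 6 can also epimerize, 7 can dehydrate to the enone, and facial control at C3 can erode by retro-aldol equilibration. The fallback sets out from 1 and comes back at 8. It closes the ring on an open-chain keto aldehyde whose future C6 oxygen is already a silyl ether, so that no lactol has to open and no free ketol exists. Fischer glycosidation of 1 in benzyl alcohol (AcCl cat., 70 °C) would give benzyl α-L-rhamnopyranoside F1. Ketalization (Me2C(OMe)2, TsOH) would give its 2,3-acetonide F2, and TBSOTf/2,6-lutidine the 4-O-TBS ether F3. Hydrogenolysis (H2, Pd(OH)2/C) would give the pyranose lactol F4, NaBH4 (EtOH, 0 °C) the 1,5-diol F5, and a double Swern oxidation the 4-O-TBS keto aldehyde F6. DBU (cat.) would close F6 by the same C2–C3 aldol to the 6-O-TBS β-hydroxy ketone F7, and TBSOTf/2,6-lutidine on F7 gives 8.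

2. Step 7 (enol triflate). The base may remove the proton at C6 instead of C2, or enolate 9 may expel the C3 silyloxide by E1cB to give the enone. The fallback sets out from 8 and comes back at 12, replaces steps 7 to 9 and involves no enolate. Non-basic Takai–Lombardo methylenation (Zn, CH2Br2, TiCl4) of 8 would give the exocyclic alkene F8. mCPBA (NaHCO3, CH2Cl2) would give the spiro epoxide F9, of which either diastereomer serves. Diethylaluminium 2,2,6,6-tetramethylpiperidide, Et2Al(NC9H18), in toluene at 0 °C would isomerize the epoxide to the allylic alcohol by concerted syn removal of the less hindered β-proton, that of the C2 methylene. This places the alkene at C1=C2 and the oxygen on C7, which is 12.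

3. Step 14 (C5 versus C4 benzoylation). The two cis hydroxyls may be poorly discriminated if the silylene does not hold the half-chair as assumed, and the benzoyl group may migrate between them. The fallback sets out from 15 and comes back at 19, replacing steps 13 to 16. It uses the opposite conformer and the complementary rule that acid opening of a cyclic orthoester leaves the ester on the axial oxygen. HF·pyridine on 15 would give the 6,7-diol F10, BzCl/collidine at −40 °C the primary benzoate F11, and TBSOTf/2,6-lutidine the 6-O-TBS ether F12. Aqueous acetic acid would give the 4,5-diol F13, in which allylic 1,2-strain between the C1 substituent and the bulky C6 silyloxy group makes O6 pseudo-axial and with it O5 axial and O4 equatorial. PhC(OMe)3 with camphorsulfonic acid would give the cyclic orthobenzoate F14, which on treatment with 80% acetic acid should open to the axial C5 benzoate F15. HF·pyridine then frees O6 and gives 19.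

**Further compounds**
F1 | step 5 | benzyl α-L-rhamnopyranoside | c1ccccc1CO[C@@H]1O[C@@H](C)[C@H](O)[C@@H](O)[C@H]1O
F2 | step 5 | benzyl 2,3-O-isopropylidene-α-L-rhamnopyranoside | c1ccccc1CO[C@@H]1O[C@@H](C)[C@H](O)[C@H]2OC(C)(C)O[C@@H]12
F3 | step 5 | benzyl 4-O-TBS-2,3-O-isopropylidene-α-L-rhamnopyranoside | c1ccccc1CO[C@@H]1O[C@@H](C)[C@H](O[Si](C)(C)C(C)(C)C)[C@H]2OC(C)(C)O[C@@H]12
F4 | step 5 | 4-O-TBS-2,3-O-isopropylidene-α-L-rhamnopyranose | O[C@@H]1O[C@@H](C)[C@H](O[Si](C)(C)C(C)(C)C)[C@H]2OC(C)(C)O[C@@H]12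
F5 | step 5 | 4-O-TBS-2,3-O-isopropylidene-L-rhamnitol | OC[C@@H]1OC(C)(C)O[C@@H]1[C@@H](O[Si](C)(C)C(C)(C)C)[C@@H](O)C
F6 | step 5 | 4-O-TBS-6-deoxy-2,3-O-isopropylidene-aldehydo-L-lyxo-hexos-5-ulose | O=C[C@@H]1OC(C)(C)O[C@@H]1[C@@H](O[Si](C)(C)C(C)(C)C)C(C)=O
F7 | step 5 | 6-O-TBS ether of 7 (C3–OH free) | O[C@@H]1CC(=O)[C@H](O[Si](C)(C)C(C)(C)C)[C@H]2OC(C)(C)O[C@@H]12
F8 | step 7 | 1-methylene analogue of 8 (C1=CH2 in place of C1=O) | CC(C)(C)[Si](C)(C)O[C@@H]1CC(=C)[C@H](O[Si](C)(C)C(C)(C)C)[C@H]2OC(C)(C)O[C@@H]12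
F9 | step 7 | C1 spiro epoxide of F8 (oxirane C1–C7) | CC(C)(C)[Si](C)(C)O[C@@H]1CC3(CO3)[C@H](O[Si](C)(C)C(C)(C)C)[C@H]2OC(C)(C)O[C@@H]12
F10 | step 14 | 3-O-acetyl-4,5-O-isopropylidene 6,7-diol | CC(=O)O[C@@H]1C=C(CO)[C@H](O)[C@H]2OC(C)(C)O[C@@H]12
F11 | step 14 | 7-O-benzoate of F10 | CC(=O)O[C@@H]1C=C(COC(=O)c3ccccc3)[C@H](O)[C@H]2OC(C)(C)O[C@@H]12
F12 | step 14 | 6-O-TBS ether of F11 | CC(=O)O[C@@H]1C=C(COC(=O)c3ccccc3)[C@H](O[Si](C)(C)C(C)(C)C)[C@H]2OC(C)(C)O[C@@H]12
F13 | step 14 | 4,5-diol from F12 | CC(=O)O[C@@H]1C=C(COC(=O)c2ccccc2)[C@H](O[Si](C)(C)C(C)(C)C)[C@@H](O)[C@H]1O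
F14 | step 14 | 4,5-O-(α-methoxybenzylidene) cyclic orthoester of F13 | CC(=O)O[C@@H]1C=C(COC(=O)c3ccccc3)[C@H](O[Si](C)(C)C(C)(C)C)[C@H]2OC(OC)(c4ccccc4)O[C@@H]12
F15 | step 14 | 5-O-benzoate of F13 (6-O-TBS ether of 19) | CC(=O)O[C@@H]1C=C(COC(=O)c2ccccc2)[C@H](O[Si](C)(C)C(C)(C)C)[C@@H](OC(=O)c2ccccc2)[C@H]1O
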